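**Strategy.** The target is a C2-symmetric 3,3''-biflavanone, and everything rests on cutting the O1–C2 bond of ring C and its twin O1''–C2'' in ring C'': both are oxa-Michael bonds of a 2'-hydroxychalcone. The precursor is therefore the open-chain, achiral bis-chalcone 9, a 2,3-bis(4-methoxybenzylidene)-1,4-diaryl-1,4-dione built by oxidative enolate dimerisation of an acetophenone and double aldol condensation. One catalytic, enantioselective double oxa-Michael cascade closes both pyranone rings and sets all four stereocentres: C2 and C2'' by the chiral catalyst, C3 and C3'' by relay, because each is α to a C4 ketone and settles trans to its neighbouring aryl group.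

Key step: step 6

Assumption 1: 2',4'-dihydroxy-6'-methoxyacetophenone (1) is taken as a catalogue compound.
Assumption 2: the amine–thiourea is used as the pseudoenantiomer that delivers the 2S sense of ring closure.

Step 1
Reactants: 1 2',4'-dihydroxy-6'-methoxyacetophenone; 2 benzyl bromide
Product: 3 1-[4-(benzyloxy)-2-hydroxy-6-methoxyphenyl]ethan-1-one
Conditions: BnBr (1.05 equiv), K2CO3 (1.1 equiv), acetone, reflux
Reagents that add atoms: benzyl bromide, BrCc1ccccc1
Why: Williamson etherification in which the 2'-OH, locked in a hydrogen bond to the acetyl carbonyl, is far less nucleophilic than the 4'-OH, so one equivalent of benzyl bromide should alkylate the 4'-oxygen only.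

Step 2
Reactants: 3 1-[4-(benzyloxy)-2-hydroxy-6-methoxyphenyl]ethan-1-one; 4 chloromethyl methyl ether
Product: 5 1-[4-(benzyloxy)-2-methoxy-6-(methoxymethoxy)phenyl]ethan-1-one
Conditions: NaH (1.1 equiv), MOMCl (1.2 equiv), DMF, 0 °C → rt
Reagents that add atoms: chloromethyl methyl ether, COCCl
Why: O-alkylation of the sodium phenoxide (NaH breaks the chelate) gives the MOM ether, which keeps the phenol from closing onto an α-functionalised ketone (benzofuranone formation) or being oxidised in step 3.

Step 3
Reactants: 5 1-[4-(benzyloxy)-2-methoxy-6-(methoxymethoxy)phenyl]ethan-1-one (2 equiv)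
Product: 6 1,4-bis[4-(benzyloxy)-2-methoxy-6-(methoxymethoxy)phenyl]butane-1,4-dione
Conditions: LiN(iPr)2 (1.1 equiv, commercial solution), THF, −78 °C; then anhydrous CuCl2 (1.1 equiv) in DMF, −78 °C → rt
Reagents that add atoms: none
Why: Oxidative homocoupling of a lithium enolate, in which one-electron oxidation by divalent copper gives an α-keto radical (or copper enolate) that dimerises at the unhindered CH2 terminus; this forms the future C3–C3'' bond and no stereocentre.

Step 4
Reactants: 6 1,4-bis[4-(benzyloxy)-2-methoxy-6-(methoxymethoxy)phenyl]butane-1,4-dione; 7 4-methoxybenzaldehyde (4 equiv)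
Product: 8 (2E,3E)-1,4-bis[4-(benzyloxy)-2-methoxy-6-(methoxymethoxy)phenyl]-2,3-bis(4-methoxybenzylidene)butane-1,4-dione
Conditions: KOH (50% aq), EtOH/THF, rt → 45 °C
Reagents that add atoms: 4-methoxybenzaldehyde, COc1ccc(C=O)cc1
Why: Double Claisen–Schmidt (crossed aldol) condensation in which each α-CH2 adds to the non-enolisable aldehyde and E1cB dehydration, driven by the push–pull anisylidene conjugation, should give the thermodynamic E,E-diene-dione; the alkene geometry disappears in step 6 and is not critical.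

Step 5
Reactants: 8 (2E,3E)-1,4-bis[4-(benzyloxy)-2-methoxy-6-(methoxymethoxy)phenyl]-2,3-bis(4-methoxybenzylidene)butane-1,4-dione
Product: 9 (2E,3E)-1,4-bis[4-(benzyloxy)-2-hydroxy-6-methoxyphenyl]-2,3-bis(4-methoxybenzylidene)butane-1,4-dione
Conditions: HCl (1.25 M in MeOH), THF, 0 °C → rt, stopped as soon as 8 is consumed
Reagents that add atoms: none
Why: Acid-catalysed acetal cleavage (transacetalisation to methanol) of the MOM ethers ortho to the carbonyl should proceed under conditions mild enough that the benzyl ethers survive and the 2'-hydroxy-6'-methoxychalcone units, which are isolable as such, do not close in an uncontrolled way.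

Step 6
Reactants: 9 (2E,3E)-1,4-bis[4-(benzyloxy)-2-hydroxy-6-methoxyphenyl]-2,3-bis(4-methoxybenzylidene)butane-1,4-dione
Product: 11 (2S,2''S,3R,3''R)-7,7''-bis(benzyloxy)-5,5''-dimethoxy-2,2''-bis(4-methoxyphenyl)-[3,3''-bichromane]-4,4''-dione, via mono-cyclised flavanone–chalcone 10 (not isolated)
Conditions: N-[3,5-bis(trifluoromethyl)phenyl]-N'-(6'-methoxycinchonan-9-yl)thiourea (20 mol %; 9-epi-quinine or 9-epi-quinidine series, using the one that gives 2S,2''S), toluene, 4 Å MS, 0 °C → rt; chromatography and crystallisation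
Reagents that add atoms: none
Why: The quinuclidine of the bifunctional catalyst deprotonates the chelated 2'-OH while the thiourea hydrogen-bonds the enone carbonyl, so the phenoxide adds to the benzylic β-carbon (oxa-Michael addition), forming O1–C2, and the cross-conjugated enolate is protonated at C3; the same event then repeats on the remaining enone of 10. The closest known reaction type is the cinchona amine–thiourea catalysed enantioselective isomerisation of α-substituted 2'-hydroxychalcones to flavanones. Rings C and C'' each close in the 6-endo-trig mode, the only geometrically reasonable attack of the phenol oxygen on its own enone. C2 and C2'' (both S) are set by the catalyst, which should shield the same β-face twice because the two enones of the C2-symmetric substrate are equivalent; C3 and C3'' (both R) follow by substrate control, each being α to a ketone and equilibrating under the amine to the diequatorial 2,3-trans arrangement. The step needs kinetic α-protonation at C3 rather than γ-protonation at the distal benzylidene carbon, which the regained anisylidene–ketone conjugation favours, and it needs the same facial sense in both closures. Any single error is drained into the separable meso diastereomer, so the C2-symmetric product should be enriched beyond the selectivity of one closure.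

Step 7
Reactants: 11 (2S,2''S,3R,3''R)-7,7''-bis(benzyloxy)-5,5''-dimethoxy-2,2''-bis(4-methoxyphenyl)-[3,3''-bichromane]-4,4''-dione
Product: 12 (2S,2''S,3R,3''R)-7,7''-dihydroxy-5,5''-dimethoxy-2,2''-bis(4-methoxyphenyl)-[3,3''-bichromane]-4,4''-dione (4',4''',5,5''-tetramethylchamaejasmin)
Conditions: H2 (1 atm), Pd/C (10% palladium on carbon), EtOAc/THF, rt
Reagents that add atoms: none
Why: Hydrogenolysis of the two benzyl ethers under neutral conditions should free the 7- and 7''-OH groups without base that could reopen ring C or epimerise C2/C3, and should leave the aryl ketones and methyl ethers untouched at ambient pressure and temperature.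

**Compound list**

1 | 2',4'-dihydroxy-6'-methoxyacetophenone | CC(=O)c1c(O)cc(O)cc1OC | starting material
2 | benzyl bromide | BrCc1ccccc1 | starting material
3 | 1-[4-(benzyloxy)-2-hydroxy-6-methoxyphenyl]ethan-1-one | CC(=O)c1c(O)cc(OCc2ccccc2)cc1OC | intermediate
4 | chloromethyl methyl ether | COCCl | starting material
5 | 1-[4-(benzyloxy)-2-methoxy-6-(methoxymethoxy)phenyl]ethan-1-one | CC(=O)c1c(OCOC)cc(OCc2ccccc2)cc1OC | intermediate
6 | 1,4-bis[4-(benzyloxy)-2-methoxy-6-(methoxymethoxy)phenyl]butane-1,4-dione | O=C(CCC(=O)c1c(OCOC)cc(OCc2ccccc2)cc1OC)c1c(OCOC)cc(OCc2ccccc2)cc1OC | intermediate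
7 | 4-methoxybenzaldehyde | COc1ccc(C=O)cc1 | starting material
8 | (2E,3E)-1,4-bis[4-(benzyloxy)-2-methoxy-6-(methoxymethoxy)phenyl]-2,3-bis(4-methoxybenzylidene)butane-1,4-dione | COc1ccc(/C=C(/C(=O)c2c(OCOC)cc(OCc3ccccc3)cc2OC)C(/C(=O)c2c(OCOC)cc(OCc3ccccc3)cc2OC)=C\c2ccc(OC)cc2)cc1 | intermediate
9 | (2E,3E)-1,4-bis[4-(benzyloxy)-2-hydroxy-6-methoxyphenyl]-2,3-bis(4-methoxybenzylidene)butane-1,4-dione | COc1ccc(/C=C(/C(=O)c2c(O)cc(OCc3ccccc3)cc2OC)C(/C(=O)c2c(O)cc(OCc3ccccc3)cc2OC)=C\c2ccc(OC)cc2)cc1 | intermediate
10 | (2S,3R)-7-(benzyloxy)-3-[(E)-3-[4-(benzyloxy)-2-hydroxy-6-methoxyphenyl]-1-(4-methoxyphenyl)-3-oxoprop-1-en-2-yl]-5-methoxy-2-(4-methoxyphenyl)chroman-4-one | COc1ccc([C@H]2Oc3cc(OCc4ccccc4)cc(OC)c3C(=O)[C@@H]2C(/C(=O)c2c(O)cc(OCc3ccccc3)cc2OC)=C\c2ccc(OC)cc2)cc1 | intermediate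
11 | (2S,2''S,3R,3''R)-7,7''-bis(benzyloxy)-5,5''-dimethoxy-2,2''-bis(4-methoxyphenyl)-[3,3''-bichromane]-4,4''-dione | COc1ccc([C@H]2Oc3cc(OCc4ccccc4)cc(OC)c3C(=O)[C@@H]2[C@H]2C(=O)c3c(OC)cc(OCc4ccccc4)cc3O[C@@H]2c2ccc(OC)cc2)cc1 | intermediate
12 | (2S,2''S,3R,3''R)-7,7''-dihydroxy-5,5''-dimethoxy-2,2''-bis(4-methoxyphenyl)-[3,3''-bichromane]-4,4''-dione | COc1ccc([C@H]2Oc3cc(O)cc(OC)c3C(=O)[C@@H]2[C@H]2C(=O)c3c(OC)cc(O)cc3O[C@@H]2c2ccc(OC)cc2)cc1 | target

**Total step count:** 7
**Longest linear sequence:** 7 steps (1 → 3 → 5 → 6 → 8 → 9 → 11 → 12)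

**Steps most likely to fail**

Step 6. The catalyst may discriminate poorly between the faces of the hindered trisubstituted enones, or turn over so slowly that uncatalysed closure competes, so that the enantiomer and the meso isomer build up. Fallback: setting out from 9, the double ring closure would be run under achiral, thermodynamic conditions (NaOAc, EtOH, reflux), which should give 11 as a racemate, that is together with its enantiomer (2R,2''R,3S,3''S)-7,7''-bis(benzyloxy)-5,5''-dimethoxy-2,2''-bis(4-methoxyphenyl)-[3,3''-bichromane]-4,4''-dione F1, beside the meso isomer (2S,2''R,3R,3''S)-7,7''-bis(benzyloxy)-5,5''-dimethoxy-2,2''-bis(4-methoxyphenyl)-[3,3''-bichromane]-4,4''-dione F2. F2 would be removed on silica or by crystallisation and F1 by preparative HPLC on a chiral stationary phase (amylose tris(3,5-dimethylphenylcarbamate)), which comes back to the route at 11.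

Step 4. The condensation may stall after the first benzylidene is installed, or the mono-condensed intermediate may drift under warm base into enedione or furan isomers before the second aldehyde adds. Fallback: setting out from 6, the bis(lithium enolate) (LiN(SiMe3)2, 2.2 equiv, THF, −78 °C) would be added to 7 to give the bis-aldol 1,4-bis[4-(benzyloxy)-2-methoxy-6-(methoxymethoxy)phenyl]-2,3-bis[hydroxy(4-methoxyphenyl)methyl]butane-1,4-dione F3 as a diastereomer mixture of no consequence. MsCl/Et3N in CH2Cl2 at 0 °C would convert it into the bis(methanesulfonate) 1,4-bis[4-(benzyloxy)-2-methoxy-6-(methoxymethoxy)phenyl]-2,3-bis[(methanesulfonyloxy)(4-methoxyphenyl)methyl]butane-1,4-dione F4, which DBU would eliminate twice in the same flask to come back to the route at 8.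

Step 3. Electron transfer from the enolate to divalent copper may be diverted into α-chlorination or oxidation of the electron-rich arene instead of C–C coupling. Fallback: setting out from 5, the enolate would be silylated (LiN(iPr)2, Me3SiCl, THF, −78 °C) to the silyl enol ether {1-[4-(benzyloxy)-2-methoxy-6-(methoxymethoxy)phenyl]ethenyloxy}trimethylsilane F5, and brominated with N-bromosuccinimide (THF, 0 °C) to 2-bromo-1-[4-(benzyloxy)-2-methoxy-6-(methoxymethoxy)phenyl]ethan-1-one F6. F6 would then alkylate the lithium enolate of a second equivalent of 5 (LiN(SiMe3)2, THF, −78 °C) in an SN2 step that comes back to the route at 6.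

**Further compounds**

F1 | step 6 | (2R,2''R,3S,3''S)-7,7''-bis(benzyloxy)-5,5''-dimethoxy-2,2''-bis(4-methoxyphenyl)-[3,3''-bichromane]-4,4''-dione | COc1ccc([C@@H]2Oc3cc(OCc4ccccc4)cc(OC)c3C(=O)[C@H]2[C@@H]2C(=O)c3c(OC)cc(OCc4ccccc4)cc3O[C@H]2c2ccc(OC)cc2)cc1
F2 | step 6 | (2S,2''R,3R,3''S)-7,7''-bis(benzyloxy)-5,5''-dimethoxy-2,2''-bis(4-methoxyphenyl)-[3,3''-bichromane]-4,4''-dione (meso) | COc1ccc([C@H]2Oc3cc(OCc4ccccc4)cc(OC)c3C(=O)[C@@H]2[C@@H]2C(=O)c3c(OC)cc(OCc4ccccc4)cc3O[C@H]2c2ccc(OC)cc2)cc1
F3 | step 4 | 1,4-bis[4-(benzyloxy)-2-methoxy-6-(methoxymethoxy)phenyl]-2,3-bis[hydroxy(4-methoxyphenyl)methyl]butane-1,4-dione (mixture of diastereomers) | COc1ccc(C(O)C(C(=O)c2c(OCOC)cc(OCc3ccccc3)cc2OC)C(C(O)c2ccc(OC)cc2)C(=O)c2c(OCOC)cc(OCc3ccccc3)cc2OC)cc1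
F4 | step 4 | 1,4-bis[4-(benzyloxy)-2-methoxy-6-(methoxymethoxy)phenyl]-2,3-bis[(methanesulfonyloxy)(4-methoxyphenyl)methyl]butane-1,4-dione (mixture of diastereomers) | COc1ccc(C(OS(C)(=O)=O)C(C(=O)c2c(OCOC)cc(OCc3ccccc3)cc2OC)C(C(OS(C)(=O)=O)c2ccc(OC)cc2)C(=O)c2c(OCOC)cc(OCc3ccccc3)cc2OC)cc1
F5 | step 3 | {1-[4-(benzyloxy)-2-methoxy-6-(methoxymethoxy)phenyl]ethenyloxy}trimethylsilane | C=C(O[Si](C)(C)C)c1c(OCOC)cc(OCc2ccccc2)cc1OC
F6 | step 3 | 2-bromo-1-[4-(benzyloxy)-2-methoxy-6-(methoxymethoxy)phenyl]ethan-1-one | BrCC(=O)c1c(OCOC)cc(OCc2ccccc2)cc1OC
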